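## Retrosynthetic overview

1. C40 = C15 + C10 + C15: two Wittig olefinations (C11=C12, then C11'=C12') of 2,7-dimethylocta-2,4,6-trienedial with two C15 phosphonium salts that differ only at C4 (CHOH in ring A, C=O in ring B).
2. Both salts come from one tertiary allylic diol: ring A keeps the C4 hydroxyl, ring B is re-oxidised. C9–C11 come from methyl vinyl ketone (cross-metathesis at the C7=C8 vinyl group) and vinylmagnesium bromide.
3. The cyclohexane ring is formed once, before any chain building, and serves as ring B directly and as ring A after reduction. Its C4(=O)–C5 bond is closed by an enantioselective, desymmetrising carbene-catalysed hydroacylation of an achiral acyclic 1,4-diene aldehyde, which also sets C5 and C6.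
4. Enabling feature: in each end ring the carbonyl (or carbinol) carbon C4 is bonded to C5, a methine carrying a CH3 group, and C5 sits on C6, which also carries the C7=C8 vinyl unit. C5–CH3 is therefore a vinyl group in disguise, C6 a latent divinylmethine, and C4(=O)–C5(CH3) the retron of a 6-exo Markovnikov hydroacylation.
5. The acyclic aldehyde comes from an Ireland–Claisen rearrangement (C1–C6 bond, quaternary C1) and a two-carbon homologation.

Key step: step 7

Assumption: (2E)-penta-2,4-dien-1-ol is taken as a catalogue compound. Carotenoid numbering is used in the text (ring C1–C6, chain C7–C15, primes for the oxo half; ring A = hydroxy ring, ring B = oxo ring).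

## Route

Step 1
Reactants: 1 (2E)-penta-2,4-dien-1-ol; 2 2-methylpropanoyl chloride
Product: 3 (2E)-penta-2,4-dien-1-yl 2-methylpropanoate
Conditions: Et3N, DMAP (cat.), CH2Cl2, 0 °C to rt
Reagents that add atoms: none
Why: DMAP-catalysed acylation of a primary allylic alcohol by an acid chloride (nucleophilic acyl substitution); no stereocentre is involved.

Step 2
Reactants: 3 (2E)-penta-2,4-dien-1-yl 2-methylpropanoate
Product: 6 3-ethenyl-2,2-dimethylpent-4-enoic acid, via silyl ketene acetal 4 (not isolated), via trimethylsilyl ester 5 (not isolated)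
Conditions: LiN(iPr)2, THF, −78 °C; Me3SiCl; −78 °C to 60 °C; then 1 M HCl
Reagents that add atoms: chlorotrimethylsilane, C[Si](C)(C)Cl (its Me3Si group is carried only by 4 and 5 and is lost on work-up; nothing of it remains in 6)
Why: Ireland–Claisen rearrangement, in which the tetrasubstituted silyl ketene acetal should undergo the [3,3]-sigmatropic shift through the proximal C=C bond of the dienyl ester, forming the bond between the quaternary carbon and the carbon that then carries two vinyl groups; the product is achiral.

Step 3
Reactants: 6 3-ethenyl-2,2-dimethylpent-4-enoic acid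
Product: 7 3-ethenyl-2,2-dimethylpent-4-en-1-ol
Conditions: LiAlH4, Et2O, 0 °C to rt; aqueous work-up
Reagents that add atoms: none
Why: LiAlH4 reduction of a carboxylic acid to the primary (neopentyl) alcohol; the isolated alkenes are inert.

Step 4
Reactants: 7 3-ethenyl-2,2-dimethylpent-4-en-1-ol
Product: 8 3-ethenyl-2,2-dimethylpent-4-enal
Conditions: Dess–Martin periodinane, CH2Cl2, 0 °C to rt
Reagents that add atoms: none
Why: Dess–Martin oxidation of a primary alcohol to an aldehyde that cannot enolise (alpha-quaternary) and is not over-oxidised under these neutral conditions.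

Step 5
Reactants: 8 3-ethenyl-2,2-dimethylpent-4-enal; 9 (triphenylphosphoranylidene)acetaldehyde
Product: 10 (2E)-5-ethenyl-4,4-dimethylhepta-2,6-dienal
Conditions: toluene, 80 °C
Reagents that add atoms: none
Why: Wittig olefination with a stabilised formyl ylide should give the (E)-enal, the temperature being held at 80 °C or below so that the 1,5-diene unit of 10 does not undergo Cope rearrangement.

Step 6
Reactants: 10 (2E)-5-ethenyl-4,4-dimethylhepta-2,6-dienal
Product: 11 5-ethenyl-4,4-dimethylhept-6-enal
Conditions: Hantzsch ester (diethyl 1,4-dihydro-2,6-dimethylpyridine-3,5-dicarboxylate), dibenzylammonium trifluoroacetate (10 mol%), THF, rt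
Reagents that add atoms: none
Why: Organocatalytic iminium-ion transfer hydrogenation should reduce only the conjugated C=C bond of the enal, leaving the aldehyde and both vinyl groups untouched; no stereocentre is formed.

Step 7
Reactants: 11 5-ethenyl-4,4-dimethylhept-6-enal
Product: 12 (2S,3S)-3-ethenyl-2,4,4-trimethylcyclohexan-1-one
Conditions: chiral aminoindanol-derived N-mesityl triazolium chloride (2-mesityl-5a,10b-dihydro-4H,6H-indeno[2,1-b][1,2,4]triazolo[4,3-d][1,4]oxazin-2-ium chloride, 20 mol%; both antipodes are available and the one that delivers the (2S,3S) series in a test run is used), DBU (20 mol%), 1,4-dioxane (0.02 M), 100 °C, Ar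
Reagents that add atoms: none
Why: Proposed new method: the triazolylidene adds to the aldehyde of 11 to give the Breslow enaminol (an acyl-anion equivalent), which adds across one unactivated vinyl group in a concerted but asynchronous ene-type (Conia-ene-like) transition state, the acyl carbon bonding to the internal alkene carbon while the enol O–H proton passes to the terminal CH2, after which the azolium alkoxide collapses to the ketone and frees the carbene; the closest known reaction type is the carbene-catalysed intramolecular hydroacylation of unactivated alkenes tethered to aromatic aldehydes (alpha-methyl chromanones, also enantioselective with chiral triazolium salts), extended here to an aliphatic aldehyde and to the desymmetrisation of a 1,4-diene, in analogy to metal-catalysed desymmetrising hydroacylations of dienyl aldehydes. The cyclohexanone ring closes 6-exo-trig, and because the proton is delivered through a five-membered array only the Markovnikov mode is possible, so the terminal CH2 becomes the C2 methyl group. C3 is set by enantiotopic-group selection: in the chair-like transition state the quaternary C(CH3)2 neighbour holds the spectator vinyl group equatorial, so that the facial bias of the chiral carbene at the acyl carbon is translated into reaction of the pro-S vinyl group only. C2 is set by the alkene face in the same chair and, being alpha to the new ketone, should in any case be equilibrated by DBU to the trans-diequatorial (2S) arrangement without touching C3. The step needs group selectivity between the two vinyl groups and cyclisation in preference to acyloin or aldol self-condensation; the first rests on the catalyst enantiomer and the rigid chair, the second on the Thorpe–Ingold effect of the gem-dimethyl group, high dilution and a base charge no larger than that of the precatalyst.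

Step 8
Reactants: 12 (2S,3S)-3-ethenyl-2,4,4-trimethylcyclohexan-1-one
Product: 13 (1S,2S,3S)-3-ethenyl-2,4,4-trimethylcyclohexan-1-ol
Conditions: NaBH4, MeOH, −20 °C
Reagents that add atoms: none
Why: Hydride reduction of a conformationally fixed cyclohexanone, in which the small hydride should attack axially (no 1,3-diaxial substituent on that face) to give the equatorial (1S) alcohol trans to the C2 methyl group under substrate control, any axial epimer being removed by chromatography.

Step 9
Reactants: 13 (1S,2S,3S)-3-ethenyl-2,4,4-trimethylcyclohexan-1-ol; 14 but-3-en-2-one (methyl vinyl ketone, excess)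
Product: 15 (3E)-4-[(1S,2S,3S)-3-hydroxy-2,6,6-trimethylcyclohexyl]but-3-en-2-one
Conditions: second-generation Hoveyda–Grubbs catalyst, RuCl2(H2IMes)(=CH-C6H4-2-OiPr) (5 mol%), CH2Cl2, 40 °C
Reagents that add atoms: none
Why: Olefin cross-metathesis of a terminal alkene with an electron-poor partner should be E-selective, tolerates the free hydroxyl group and leaves the three stereocentres untouched.

Step 10
Reactants: 15 (3E)-4-[(1S,2S,3S)-3-hydroxy-2,6,6-trimethylcyclohexyl]but-3-en-2-one; 16 vinylmagnesium bromide (3 equiv)
Product: 17 (1S,2S,3S)-3-[(1E)-3-hydroxy-3-methylpenta-1,4-dien-1-yl]-2,4,4-trimethylcyclohexan-1-ol (both configurations at the tertiary carbinol)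
Conditions: THF, −78 °C to 0 °C, addition of 15 to the Grignard reagent; aq. NH4Cl
Reagents that add atoms: none
Why: 1,2-Addition of a vinyl Grignard reagent to the methyl enone (the vinyl-ionol type of carbinol synthesis), one equivalent being consumed by the ring hydroxyl group; the new carbinol centre is an inconsequential mixture that is erased in steps 11 and 14.

Step 11
Reactants: 17 (1S,2S,3S)-3-[(1E)-3-hydroxy-3-methylpenta-1,4-dien-1-yl]-2,4,4-trimethylcyclohexan-1-ol
Product: 18 [(2E,4E)-5-[(1S,2S,3S)-3-hydroxy-2,6,6-trimethylcyclohexyl]-3-methylpenta-2,4-dien-1-yl]triphenylphosphonium bromide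
Conditions: Ph3P·HBr, MeOH, rt; crystallisation
Reagents that add atoms: triphenylphosphine hydrobromide, [PH+](c1ccccc1)(c1ccccc1)c1ccccc1.[Br-]
Why: Acid-mediated ionisation of the bis-allylic tertiary alcohol to a pentadienyl cation and capture by PPh3 at the unhindered terminal carbon (allylic transposition, the standard C15 Wittig-salt formation) should give the (2E,4E)-dienyl salt, the non-allylic secondary hydroxyl group being inert.

Step 12
Reactants: 18 hydroxy C15 phosphonium bromide; 19 (2E,4E,6E)-2,7-dimethylocta-2,4,6-trienedial (3 equiv)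
Product: 22 (2E,4E,6E,8E,10E,12E)-13-[(1S,2S,3S)-3-hydroxy-2,6,6-trimethylcyclohexyl]-2,7,11-trimethyltrideca-2,4,6,8,10,12-hexaenal, via phosphorus ylide 20 (not isolated), via 8Z olefin isomer 21 (not isolated)
Conditions: NaOMe, CH2Cl2/MeOH, 0 °C, slow addition of base to 18 + 19; then n-heptane, 90 °C, N2, dark
Reagents that add atoms: none
Why: Wittig olefination of the semi-stabilised allylic ylide with an excess of the symmetrical dialdehyde should give the mono-olefination product, the new C11=C12 bond forming as an E/Z mixture whose congested Z component is converted thermally to E.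

Step 13
Reactants: 17 (1S,2S,3S)-3-[(1E)-3-hydroxy-3-methylpenta-1,4-dien-1-yl]-2,4,4-trimethylcyclohexan-1-ol
Product: 23 (2S,3S)-3-[(1E)-3-hydroxy-3-methylpenta-1,4-dien-1-yl]-2,4,4-trimethylcyclohexan-1-one
Conditions: Dess–Martin periodinane, pyridine, CH2Cl2, 0 °C
Reagents that add atoms: none
Why: Dess–Martin oxidation should convert only the secondary alcohol (the tertiary carbinol cannot be oxidised and pyridine buffers the acetic acid so that it does not ionise), and the centre alpha to the new ketone already has the stable trans-diequatorial configuration.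

Step 14
Reactants: 23 (2S,3S)-3-[(1E)-3-hydroxy-3-methylpenta-1,4-dien-1-yl]-2,4,4-trimethylcyclohexan-1-one
Product: 24 [(2E,4E)-3-methyl-5-[(1S,2S)-2,6,6-trimethyl-3-oxocyclohexyl]penta-2,4-dien-1-yl]triphenylphosphonium bromide
Conditions: Ph3P·HBr, MeOH, rt; crystallisation
Reagents that add atoms: triphenylphosphine hydrobromide, [PH+](c1ccccc1)(c1ccccc1)c1ccccc1.[Br-]
Why: Same allylic transposition with phosphine capture as in step 11; the ring ketone is inert and its alpha centre, if it enolises under the acid, returns to the trans arrangement.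

Step 15
Reactants: 22 hydroxy C25 aldehyde; 24 oxo C15 phosphonium bromide
Product: 27 (4S,5S,6S,5'S,6'S)-4-hydroxy-5,6,5',6'-tetrahydro-β,β-caroten-4'-one (the target, all-E), via phosphorus ylide 25 (not isolated), via 11'Z olefin isomer 26 (not isolated)
Conditions: NaOMe, CH2Cl2/MeOH, 0 °C to rt; then n-heptane, 90 °C, N2, dark; crystallisation
Reagents that add atoms: none
Why: Wittig olefination in which the allylic ylide should react with the polyenal far faster than with the hindered ring ketone (oxo end groups are carried unprotected through such couplings), followed by thermal Z-to-E isomerisation of the new C11'=C12' bond; the ring stereocentres are not alpha to any group activated under these conditions except C5', which is already in its stable configuration.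

## Compound list

1 | (2E)-penta-2,4-dien-1-ol | OC/C=C/C=C | starting material
2 | 2-methylpropanoyl chloride | CC(C)C(=O)Cl | starting material
3 | (2E)-penta-2,4-dien-1-yl 2-methylpropanoate | CC(C)C(=O)OC/C=C/C=C | intermediate
4 | trimethyl({2-methyl-1-[(2E)-penta-2,4-dien-1-yloxy]prop-1-en-1-yl}oxy)silane (silyl ketene acetal) | CC(C)=C(OC/C=C/C=C)O[Si](C)(C)C | intermediate (not isolated)
5 | trimethylsilyl 3-ethenyl-2,2-dimethylpent-4-enoate | C=CC(C=C)C(C)(C)C(=O)O[Si](C)(C)C | intermediate (not isolated)
6 | 3-ethenyl-2,2-dimethylpent-4-enoic acid | C=CC(C=C)C(C)(C)C(=O)O | intermediate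
7 | 3-ethenyl-2,2-dimethylpent-4-en-1-ol | C=CC(C=C)C(C)(C)CO | intermediate
8 | 3-ethenyl-2,2-dimethylpent-4-enal | C=CC(C=C)C(C)(C)C=O | intermediate
9 | (triphenylphosphoranylidene)acetaldehyde | O=CC=P(c1ccccc1)(c1ccccc1)c1ccccc1 | starting material
10 | (2E)-5-ethenyl-4,4-dimethylhepta-2,6-dienal | C=CC(C=C)C(C)(C)/C=C/C=O | intermediate
11 | 5-ethenyl-4,4-dimethylhept-6-enal | C=CC(C=C)C(C)(C)CCC=O | intermediate
12 | (2S,3S)-3-ethenyl-2,4,4-trimethylcyclohexan-1-one | C=C[C@H]1[C@H](C)C(=O)CCC1(C)C | intermediate
13 | (1S,2S,3S)-3-ethenyl-2,4,4-trimethylcyclohexan-1-ol | C=C[C@H]1[C@H](C)[C@@H](O)CCC1(C)C | intermediate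
14 | but-3-en-2-one (methyl vinyl ketone) | CC(=O)C=C | starting material
15 | (3E)-4-[(1S,2S,3S)-3-hydroxy-2,6,6-trimethylcyclohexyl]but-3-en-2-one | CC(=O)/C=C/[C@H]1[C@H](C)[C@@H](O)CCC1(C)C | intermediate
16 | vinylmagnesium bromide | C=C[Mg]Br | starting material
17 | (1S,2S,3S)-3-[(1E)-3-hydroxy-3-methylpenta-1,4-dien-1-yl]-2,4,4-trimethylcyclohexan-1-ol (both configurations at the tertiary carbinol) | C=CC(C)(O)/C=C/[C@H]1[C@H](C)[C@@H](O)CCC1(C)C | intermediate
18 | [(2E,4E)-5-[(1S,2S,3S)-3-hydroxy-2,6,6-trimethylcyclohexyl]-3-methylpenta-2,4-dien-1-yl]triphenylphosphonium bromide | [Br-].c1ccccc1[P+](c1ccccc1)(c1ccccc1)C/C=C(C)/C=C/[C@H]1[C@H](C)[C@@H](O)CCC1(C)C | intermediate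
19 | (2E,4E,6E)-2,7-dimethylocta-2,4,6-trienedial | O=C/C(C)=C/C=C/C=C(C)/C=O | starting material
20 | (2E,4E)-5-[(1S,2S,3S)-3-hydroxy-2,6,6-trimethylcyclohexyl]-3-methylpenta-2,4-dien-1-ylidene(triphenyl)phosphorane | c1ccccc1P(c1ccccc1)(c1ccccc1)=C/C=C(C)/C=C/[C@H]1[C@H](C)[C@@H](O)CCC1(C)C | intermediate (not isolated)
21 | (2E,4E,6E,8Z,10E,12E)-13-[(1S,2S,3S)-3-hydroxy-2,6,6-trimethylcyclohexyl]-2,7,11-trimethyltrideca-2,4,6,8,10,12-hexaenal | O=C/C(C)=C/C=C/C=C(C)/C=C\C=C(C)\C=C\[C@H]1[C@H](C)[C@@H](O)CCC1(C)C | intermediate (not isolated)
22 | (2E,4E,6E,8E,10E,12E)-13-[(1S,2S,3S)-3-hydroxy-2,6,6-trimethylcyclohexyl]-2,7,11-trimethyltrideca-2,4,6,8,10,12-hexaenal | O=C/C(C)=C/C=C/C=C(C)/C=C/C=C(C)/C=C/[C@H]1[C@H](C)[C@@H](O)CCC1(C)C | intermediate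
23 | (2S,3S)-3-[(1E)-3-hydroxy-3-methylpenta-1,4-dien-1-yl]-2,4,4-trimethylcyclohexan-1-one (both configurations at the tertiary carbinol) | C=CC(C)(O)/C=C/[C@H]1[C@H](C)C(=O)CCC1(C)C | intermediate
24 | [(2E,4E)-3-methyl-5-[(1S,2S)-2,6,6-trimethyl-3-oxocyclohexyl]penta-2,4-dien-1-yl]triphenylphosphonium bromide | [Br-].c1ccccc1[P+](c1ccccc1)(c1ccccc1)C/C=C(C)/C=C/[C@H]1[C@H](C)C(=O)CCC1(C)C | intermediate
25 | (2E,4E)-3-methyl-5-[(1S,2S)-2,6,6-trimethyl-3-oxocyclohexyl]penta-2,4-dien-1-ylidene(triphenyl)phosphorane | c1ccccc1P(c1ccccc1)(c1ccccc1)=C/C=C(C)/C=C/[C@H]1[C@H](C)C(=O)CCC1(C)C | intermediate (not isolated)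
26 | (11'Z)-isomer of the target | CC(/C=C/C=C(C)/C=C/[C@H]1[C@H](C)[C@@H](O)CCC1(C)C)=C\C=C\C=C(C)\C=C/C=C(C)/C=C/[C@H]1[C@H](C)C(=O)CCC1(C)C | intermediate (not isolated)
27 | (4S,5S,6S,5'S,6'S)-4-hydroxy-5,6,5',6'-tetrahydro-β,β-caroten-4'-one, all-E (CNP0107241.1) | CC(/C=C/C=C(C)/C=C/[C@H]1[C@H](C)[C@@H](O)CCC1(C)C)=C\C=C\C=C(C)\C=C\C=C(C)\C=C\[C@H]1[C@H](C)C(=O)CCC1(C)C | target

## Step count and risks

Total step count: 15. Longest linear sequence: 13 steps (steps 1–10, 13, 14, 15; the branch 1–10, 11, 12, 15 is equally long).

Steps most likely to fail: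

Step 7 (proposed new method). The carbon–carbon bond formation from the aliphatic Breslow intermediate may be too slow relative to acyloin or aldol self-condensation, or the two vinyl groups may be poorly discriminated. The fallback sets out from 11 and uses known radical chemistry followed by a resolution. Radical-chain hydroacylation under polarity-reversal catalysis (tert-dodecanethiol, azo initiator, chlorobenzene, 100 °C, high dilution) would generate the acyl radical, which closes 6-exo-trig onto either vinyl group. After equilibration with DBU this should give racemic trans-3-ethenyl-2,4,4-trimethylcyclohexan-1-one F1. Reduction with NaBH4 would give racemic (1S*,2S*,3S*)-3-ethenyl-2,4,4-trimethylcyclohexan-1-ol F2. Lipase-catalysed acylation (Candida antarctica lipase B, vinyl acetate, hexane) should, by the usual enantiopreference of lipases for secondary alcohols, acetylate the (1R) enantiomer to (1R,2R,3R)-3-ethenyl-2,4,4-trimethylcyclohexyl acetate F3 and leave the (1S,2S,3S) alcohol, which is 13, where the route is rejoined.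

Step 9. Productive metathesis at the vinyl group, which is shielded by the quaternary carbon and the methyl-bearing methine, may be slow, so that catalyst decomposition and self-metathesis of the ketone partner take over. The fallback sets out from 13. Ozonolysis (O3, CH2Cl2/MeOH, −78 °C; Me2S) would give (1S,2S,3S)-3-hydroxy-2,6,6-trimethylcyclohexane-1-carbaldehyde F4. Wittig olefination with 1-(triphenylphosphoranylidene)propan-2-one in toluene at 60 °C should then give the (E)-enone 15, where the route is rejoined.

Step 5. Olefination of the hindered neopentyl aldehyde may be incomplete at a temperature that still avoids Cope rearrangement of the 1,5-diene product, and double homologation may compete. The fallback sets out from 8 and moves to the ester oxidation level. Horner–Wadsworth–Emmons reaction with trimethyl phosphonoacetate (NaH, THF, 0 °C to rt) would give methyl (2E)-5-ethenyl-4,4-dimethylhepta-2,6-dienoate F5. Conjugate reduction with Mg in MeOH should give methyl 5-ethenyl-4,4-dimethylhept-6-enoate F6, and iBu2AlH (CH2Cl2, −78 °C) would reduce it to the aldehyde 11, where the route is rejoined.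

Further compounds

F1 | step 7 | racemic trans-3-ethenyl-2,4,4-trimethylcyclohexan-1-one | C=C[C@H]1[C@H](C)C(=O)CCC1(C)C.C=C[C@@H]1[C@@H](C)C(=O)CCC1(C)C
F2 | step 7 | racemic (1S*,2S*,3S*)-3-ethenyl-2,4,4-trimethylcyclohexan-1-ol | C=C[C@H]1[C@H](C)[C@@H](O)CCC1(C)C.C=C[C@@H]1[C@@H](C)[C@H](O)CCC1(C)C
F3 | step 7 | (1R,2R,3R)-3-ethenyl-2,4,4-trimethylcyclohexyl acetate | C=C[C@@H]1[C@@H](C)[C@H](OC(C)=O)CCC1(C)C
F4 | step 9 | (1S,2S,3S)-3-hydroxy-2,6,6-trimethylcyclohexane-1-carbaldehyde | O=C[C@H]1[C@H](C)[C@@H](O)CCC1(C)C
F5 | step 5 | methyl (2E)-5-ethenyl-4,4-dimethylhepta-2,6-dienoate | C=CC(C=C)C(C)(C)/C=C/C(=O)OC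
F6 | step 5 | methyl 5-ethenyl-4,4-dimethylhept-6-enoate | C=CC(C=C)C(C)(C)CCC(=O)OC
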